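## Structural features

The target (C20H32O5) is a cembranolide. It has a 14-membered carbocycle (C1–C14, cembrane numbering; C1 carries the propionate unit C15(C17)–C16; C18, C19, C20 are the carbons on C4, C8, C12) whose C1 and C3 are bridged by a six-membered lactone C16(=O)–O–C3. On the lactone ring the two macrocycle branches (C14 on C1, C4 on C3) are cis and the C15 methyl is trans to C14. C4 is a tertiary carbinol whose OH is anti to the lactone oxygen on C3, which is the pattern of an E-C3=C4 epoxide opened at C3 with inversion. Farther round the ring are the secondary allylic alcohol C7 (R) next to the exocyclic methylene C8=C19 and the trans trisubstituted epoxide C11/C12 (S,S). The three stereo-clusters (C15/C1/C3/C4, C7, C11/C12) are separated by CH2–CH2 pairs, so none can control another through bonds. Fragile groups are the epoxide (acid, attack by C7–OH), the lactone with its epimerisable C15, and the 1,1-disubstituted allylic alcohol. The real difficulty is closing the 14-membered carbocycle and setting seven centres across it. The key step exploits the array C7(O)–C6H2–C5H2–C4(Me)(O)–C3(O): with C7 as a ketone and C3=C4 as an E-olefin it is a γ,δ-unsaturated ketone, the retron of a Claisen rearrangement, and because C7 and C3 both lie in the ring, the retro-[3,3] step exchanges the ring bond C5–C6 for a C7–O–C3 link and turns the 14-membered carbocycle into a 12-membered lactone.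

## Logic of the disconnections

31 ⇒ 29. Cut the lactone bond O–C3 and the four C–O bonds of the two oxiranes. The O–C3/C4–OH pair is the anti-adduct of an E-C3=C4 olefin, and both oxiranes (3S,4S before opening; 11S,12S) have the same local substitution pattern and the same sense. Four stereocentres and one ring are removed, leaving a triene acid with three stereocentres. The forward step needs catalyst-controlled epoxidation of two ring olefins in the presence of C8=C19, and 6-exo opening at C3 by the carboxylate only.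

29 ⇒ 26. Cut the C7–H bond (ketone) and lower C16 to a silyl ether. The C7 centre then comes from a reagent-controlled enone reduction, and C16 is masked in a form that survives carbonyl methylenation. The forward steps need a primary-selective oxidation beside the C7 hydroxyl.

26 ⇒ 25 (key). Cut C5–C6 and reconnect C3 to the C7 oxygen. This retro-Claisen turns the 14-membered carbocycle into a 12-membered cyclic enol ether, and removes the need to control C3. The forward step needs a chair [3,3] shift that delivers E-C3=C4, and mild handling of an acid-labile dienol ether and an α-methylene ketone.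

25 ⇒ 21. Cut the one-carbon units C6 (from the lactone carbonyl) and C19 (α to it). Both are added to a plain macrolactone that has a single carbonyl and a single α-position, so no regiochemical question arises.

21 ⇒ 19. Cut the ester bond C7(O)–O–C3. Macrolactonisation is the most reliable closure of a 12-membered ring; it needs high dilution and tolerates both C3 epimers.

19 ⇒ 16 + 17. Cut C10–C11 (sp2–sp3). The E-geometry of C11=C12 is fixed beforehand in the iodoalkene; the coupling must retain it.

16 ⇒ 13. Cut C12–C20 and C11–I (syn carbometalation of a terminal alkyne) and the C16 silyl ether. This gives a simple alkyne diol; the carbometalation must place the methyl on the internal carbon.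

13 ⇒ 10 + 11. Cut C3–C4. An isopropenyl nucleophile adds to a lactol; no stereocontrol is asked for.

10 ⇒ 6 + 7. Cut C1–C14. Conjugate addition to a six-membered unsaturated lactone sets C1 trans to the C15 methyl; the ring supplies the facial bias.

6 ⇒ 1. Cut C1=C2 (Z-olefination) and the lactone C–O bond. C15 comes from the chiral pool; the Z-olefin is required for ring closure.

## Other disconnections considered

Alternative 1: cut C7–C8, the bond most chemists would draw first. An intramolecular Nozaki–Hiyama–Kishi coupling of the iodoalkene aldehyde A1 would give 31 directly. The closure addresses only C7, and that centre would be set by remote induction without a reliable model. All six other stereocentres, the lactone and the acid-sensitive epoxide must be built in an open chain by three separate asymmetric operations and then exposed to Lewis-acidic chromium(III). The chosen plan forms the ring before any oxygen stereocentre exists and then sets C3, C4, C11 and C12 in one operation.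

Alternative 2: cut C5–C6 at the β-keto ester level. The 14-membered β-keto macrolactone A2 would undergo a palladium-catalysed decarboxylative allylation (Carroll-type ring contraction) to the ketone A3. After loss of CO2, A3 has two nearly equivalent α-methylene groups (C6 and C8), so C19 cannot be placed regioselectively. Putting C19 in beforehand would require an α′-methylene β-keto ester that is prone to Michael addition. The π-allyl/enolate ion pair can also scramble olefin geometry and cross over between molecules. The concerted [3,3] variant chosen keeps C19 in place and fixes the E geometry in a chair.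

Alternative 3: late allylic C–H oxidation. The 7,8-olefin A4 (C19 as methyl, lactone and epoxide in place) would undergo a photochemical Schenck ene reaction with singlet oxygen to the hydroperoxide A5, which is reduced to 31. The more substituted side of the C7=C8 bond offers both C19–H and C6–H, so a tertiary C8 hydroperoxide is an equally plausible outcome, and the C7 configuration would depend on ring conformation alone. A4 would also need two of three trisubstituted ring olefins epoxidised selectively, and its macrocycle would still need a conventional closure.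

Key step: step 16

Remark: C3 is carried as a mixture of epimers from 12 to 25 (drawn without configuration); this is inconsequential because C3 becomes sp2 in step 16. Reagents 7, 11, 17, the Tebbe reagent and the L-fructose-derived epoxidation ketone are taken as commercial.

## Steps

Step 1
Reactants: 1 methyl (R)-3-hydroxy-2-methylpropanoate
Product: 2 methyl (R)-3-[(tert-butyldimethylsilyl)oxy]-2-methylpropanoate
Conditions: TBSCl, imidazole, DMF, 0 °C → rt
Reagents that add atoms: tert-butyldimethylsilyl chloride, CC(C)(C)[Si](C)(C)Cl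
Why: Silylation of the primary alcohol; the stereocentre (future C15) is not involved.

Step 2
Reactants: 2 methyl (R)-3-[(tert-butyldimethylsilyl)oxy]-2-methylpropanoate
Product: 3 (R)-3-[(tert-butyldimethylsilyl)oxy]-2-methylpropanal
Conditions: DIBAL-H (1.05 equiv), CH2Cl2, −78 °C; Rochelle salt work-up
Reagents that add atoms: none
Why: DIBAL reduction of an ester at −78 °C stops at the aluminium hemiacetal, which gives the aldehyde on work-up; the α-centre is labile, so 3 should be used at once without chromatography.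

Step 3
Reactants: 3 (R)-3-[(tert-butyldimethylsilyl)oxy]-2-methylpropanal
Product: 4 methyl (S,Z)-5-[(tert-butyldimethylsilyl)oxy]-4-methylpent-2-enoate
Conditions: (CF3CH2O)2P(O)CH2CO2Me, KHMDS, 18-crown-6, THF, −78 °C
Reagents that add atoms: methyl bis(2,2,2-trifluoroethyl)phosphonoacetate, COC(=O)CP(=O)(OCC(F)(F)F)OCC(F)(F)F
Why: Still–Gennari olefination; the electron-poor phosphonate under dissociating conditions eliminates from the kinetic adduct and should give the Z-enoate (C1=C2) needed for lactonisation.

Step 4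
Reactants: 4 methyl (S,Z)-5-[(tert-butyldimethylsilyl)oxy]-4-methylpent-2-enoate
Product: 6 (S)-5-methyl-5,6-dihydro-2H-pyran-2-one, via hydroxy Z-ester 5 (not isolated)
Conditions: TsOH·H2O (10 mol %), MeOH, rt; then toluene, 60 °C
Reagents that add atoms: none
Why: Acidic methanolysis removes the silyl group, and the primary alcohol, held cis to the ester by the Z-olefin, closes the unsaturated six-membered lactone by transesterification.

Step 5
Reactants: 6 (S)-5-methyl-5,6-dihydro-2H-pyran-2-one; 7 (4-bromobut-1-yn-1-yl)trimethylsilane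
Product: 9 (4R,5S)-5-methyl-4-[4-(trimethylsilyl)but-3-yn-1-yl]tetrahydro-2H-pyran-2-one, via Grignard reagent 8 (not isolated)
Conditions: 7, Mg, THF, 40 °C; then CuBr·SMe2 (20 mol %), THF, −78 → −40 °C, add 6; aq NH4Cl
Reagents that add atoms: none
Why: Copper-catalysed conjugate addition of a Grignard reagent; the alkyl group should add to the β-carbon (C1) of the half-chair lactone on the face opposite the adjacent C15 methyl (1,2-induction), giving the 4,5-trans lactone, which is the C1(R)/C15(S) pair of the target.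

Step 6
Reactants: 9 (4R,5S)-5-methyl-4-[4-(trimethylsilyl)but-3-yn-1-yl]tetrahydro-2H-pyran-2-one
Product: 10 (4R,5S)-5-methyl-4-[4-(trimethylsilyl)but-3-yn-1-yl]tetrahydro-2H-pyran-2-ol (lactol, anomer mixture)
Conditions: DIBAL-H (1.1 equiv), CH2Cl2, −78 °C; Rochelle salt work-up
Reagents that add atoms: none
Why: Partial reduction of a δ-lactone to the lactol; the aluminium acetal is stable at −78 °C until work-up and the alkynylsilane is untouched.

Step 7
Reactants: 10 (4R,5S)-5-methyl-4-[4-(trimethylsilyl)but-3-yn-1-yl]tetrahydro-2H-pyran-2-ol; 11 isopropenylmagnesium bromide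
Product: 13 (2S,3R,5RS)-3-(but-3-yn-1-yl)-2,6-dimethylhept-6-ene-1,5-diol, via silylalkyne diol 12 (not isolated)
Conditions: 11 (4 equiv), THF, 0 °C → rt; then MeOH, K2CO3, rt
Reagents that add atoms: none
Why: Grignard addition to the open hydroxy-aldehyde form of the lactol makes the C3–C4 bond; C3 is formed as an epimer mixture on purpose because it becomes sp2 in step 16; K2CO3/MeOH then cleaves the alkynyl C–Si bond.

Step 8
Reactants: 13 (2S,3R,5RS)-3-(but-3-yn-1-yl)-2,6-dimethylhept-6-ene-1,5-diol
Product: 14 (3RS,5R,6S)-5-(but-3-yn-1-yl)-7-[(tert-butyldimethylsilyl)oxy]-2,6-dimethylhept-1-en-3-ol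
Conditions: TBSCl (1.05 equiv), imidazole, CH2Cl2, −20 → 0 °C
Reagents that add atoms: tert-butyldimethylsilyl chloride, CC(C)(C)[Si](C)(C)Cl
Why: Selective silylation of the primary (C16) hydroxyl over the hindered secondary allylic (C3) hydroxyl with one equivalent of silyl chloride.

Step 9
Reactants: 14 (3RS,5R,6S)-5-(but-3-yn-1-yl)-7-[(tert-butyldimethylsilyl)oxy]-2,6-dimethylhept-1-en-3-ol
Product: 16 (3RS,5R,6S)-7-[(tert-butyldimethylsilyl)oxy]-5-[(E)-4-iodo-3-methylbut-3-en-1-yl]-2,6-dimethylhept-1-en-3-ol, via alkenylalane 15 (not isolated)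
Conditions: AlMe3 (3 equiv), Cp2ZrCl2 (0.3 equiv), CH2Cl2, 0 °C → rt; then I2, THF, −30 → 0 °C; aq Na2S2O3
Reagents that add atoms: trimethylaluminium, C[Al](C)C; iodine, II
Why: Zirconium-catalysed carboalumination (Negishi) adds Me–Al syn across the terminal alkyne with methyl on the internal carbon (C12), and iodinolysis with retention gives the E-iodide; the C3 hydroxyl is carried as its aluminium alkoxide and the 1,1-disubstituted alkene should not react.

Step 10
Reactants: 16 (3RS,5R,6S)-7-[(tert-butyldimethylsilyl)oxy]-5-[(E)-4-iodo-3-methylbut-3-en-1-yl]-2,6-dimethylhept-1-en-3-ol; 17 (4-ethoxy-4-oxobutyl)zinc bromide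
Product: 18 ethyl (5E,9R,11RS)-9-[(2S)-1-[(tert-butyldimethylsilyl)oxy]propan-2-yl]-11-hydroxy-6,12-dimethyltrideca-5,12-dienoate
Conditions: 17 (2.5 equiv, THF), Pd(dppf)Cl2 (5 mol %), THF/NMP, 50 °C
Reagents that add atoms: none
Why: Negishi sp2–sp3 cross-coupling forms C10–C11 with retention of the E geometry; the ester-bearing alkylzinc tolerates the free hydroxyl and the silyl ether.

Step 11
Reactants: 18 ethyl (5E,9R,11RS)-9-[(2S)-1-[(tert-butyldimethylsilyl)oxy]propan-2-yl]-11-hydroxy-6,12-dimethyltrideca-5,12-dienoate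
Product: 19 (5E,9R,11RS)-9-[(2S)-1-[(tert-butyldimethylsilyl)oxy]propan-2-yl]-11-hydroxy-6,12-dimethyltrideca-5,12-dienoic acid
Conditions: LiOH·H2O, THF/MeOH/H2O, rt; then 1 M HCl to pH 4
Reagents that add atoms: lithium hydroxide, [Li+].[OH-]
Why: Saponification of the ethyl ester; a primary TBS ether is stable to aqueous LiOH at room temperature.

Step 12
Reactants: 19 (5E,9R,11RS)-9-[(2S)-1-[(tert-butyldimethylsilyl)oxy]propan-2-yl]-11-hydroxy-6,12-dimethyltrideca-5,12-dienoic acid
Product: 21 (6E,10R,12RS)-10-[(2S)-1-[(tert-butyldimethylsilyl)oxy]propan-2-yl]-7-methyl-12-(prop-1-en-2-yl)oxacyclododec-6-en-2-one, via mixed anhydride 20 (not isolated)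
Conditions: 2,4,6-Cl3C6H2COCl, Et3N, THF, rt; then slow addition to DMAP, toluene, 80 °C (1 mM)
Reagents that add atoms: none
Why: Yamaguchi macrolactonisation; the acyl-DMAP species is trapped by the C3 hydroxyl under high dilution, and the E-olefin and the planar ester reduce transannular strain in the 12-membered ring; both C3 epimers can close.

Step 13
Reactants: 21 (6E,10R,12RS)-10-[(2S)-1-[(tert-butyldimethylsilyl)oxy]propan-2-yl]-7-methyl-12-(prop-1-en-2-yl)oxacyclododec-6-en-2-one
Product: 22 (6E,10R,12RS)-10-[(2S)-1-[(tert-butyldimethylsilyl)oxy]propan-2-yl]-3-[(dimethylamino)methyl]-7-methyl-12-(prop-1-en-2-yl)oxacyclododec-6-en-2-one (mixture at ring C3)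
Conditions: LDA (1.2 equiv), THF, −78 °C; then Me2N=CH2+ I−, −78 → −30 °C
Reagents that add atoms: Eschenmoser's salt (N,N-dimethylmethyleneiminium iodide), C[N+](C)=C.[I-]
Why: Mannich reaction of the kinetic lactone enolate (the only α-position is C8) with the iminium salt; at −78 °C the enolate is trapped well below the temperature at which an ester-enolate Claisen could compete.

Step 14
Reactants: 22 (6E,10R,12RS)-10-[(2S)-1-[(tert-butyldimethylsilyl)oxy]propan-2-yl]-3-[(dimethylamino)methyl]-7-methyl-12-(prop-1-en-2-yl)oxacyclododec-6-en-2-one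
Product: 24 (6E,10R,12RS)-10-[(2S)-1-[(tert-butyldimethylsilyl)oxy]propan-2-yl]-7-methyl-3-methylidene-12-(prop-1-en-2-yl)oxacyclododec-6-en-2-one, via ammonium iodide 23 (not isolated)
Conditions: MeI, CH2Cl2/MeOH, rt; then DBU, CH2Cl2, rt
Reagents that add atoms: none
Why: Quaternisation makes trimethylamine a leaving group and E1cB elimination gives the α-methylene lactone (C8=C19).

Step 15
Reactants: 24 (6E,10R,12RS)-10-[(2S)-1-[(tert-butyldimethylsilyl)oxy]propan-2-yl]-7-methyl-3-methylidene-12-(prop-1-en-2-yl)oxacyclododec-6-en-2-one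
Product: 25 (6E,10R,12RS)-10-[(2S)-1-[(tert-butyldimethylsilyl)oxy]propan-2-yl]-7-methyl-2,3-dimethylidene-12-(prop-1-en-2-yl)oxacyclododec-6-ene
Conditions: Tebbe reagent (1.5 equiv), pyridine, THF/toluene, −40 → 0 °C; 15 % aq NaOH quench; filtration through basic alumina
Reagents that add atoms: Tebbe reagent, C[Al-]1(C)C[Ti]([Cl+]1)(C2C=CC=C2)C2C=CC=C2
Why: Tebbe methylenation of the lactone carbonyl ([2+2] with the titanium methylidene, cycloreversion driven by the Ti=O bond) gives the enol ether C7=C6 at low temperature, where no rearrangement occurs yet; basic work-up preserves the acid-labile dienol ether.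

Step 16
Reactants: 25 (6E,10R,12RS)-10-[(2S)-1-[(tert-butyldimethylsilyl)oxy]propan-2-yl]-7-methyl-2,3-dimethylidene-12-(prop-1-en-2-yl)oxacyclododec-6-ene
Product: 26 (5E,9R,11E)-9-[(2S)-1-[(tert-butyldimethylsilyl)oxy]propan-2-yl]-6,12-dimethyl-2-methylidenecyclotetradeca-5,11-dien-1-one
Conditions: toluene (1 mM, degassed, base-washed glass), BHT (cat.), 125 °C, sealed vessel
Reagents that add atoms: none
Why: Claisen rearrangement, a [3,3]-sigmatropic shift of the allyl vinyl ether C6=C7–O–C3–C4=C5: the C3–O bond breaks as the C5–C6 bond forms through a chair six-membered transition state, and the new C7=O bond makes it irreversible. The closest known reaction type is the lactone-methylenation/Claisen ring expansion of 2-methylidene oxacycles that carry an alkenyl group on the carbinol carbon, applied here to a 12-membered ring. The ring closed is the 14-membered carbocycle, formed by two-carbon ring expansion in which the oxygen bridge between C7 and C3 is replaced by the chain C6–C5–C4, so the macrocycle arises in an intraannular event with the entropy cost of a six-membered transition state and no end-to-end encounter. No new stereocentre is created; the stereogenic element formed is the C3=C4 double bond, and its E geometry should follow from C2 sitting pseudo-equatorial on C3 in the chair, which avoids the 1,3-diaxial contact with the substituent on C7 (C8). Because C3 becomes sp2, both C3 epimers of 25 converge on 26. The selectivity needed is [3,3] shift over ionisation of the allylic C3–O bond, hydrolysis of the dienol ether and dimerisation of the α-methylene ketone; neutral non-polar medium, base-washed glass, 1 mM concentration and a radical inhibitor secure it. Only C6=C7 is an enol ether double bond, so no second [3,3] pathway exists.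

Step 17
Reactants: 26 (5E,9R,11E)-9-[(2S)-1-[(tert-butyldimethylsilyl)oxy]propan-2-yl]-6,12-dimethyl-2-methylidenecyclotetradeca-5,11-dien-1-one
Product: 27 (1R,5E,9R,11E)-9-[(2S)-1-[(tert-butyldimethylsilyl)oxy]propan-2-yl]-6,12-dimethyl-2-methylidenecyclotetradeca-5,11-dien-1-ol
Conditions: (S)-2-methyl-CBS-oxazaborolidine (0.5 equiv), catecholborane, toluene, −78 °C
Reagents that add atoms: none
Why: CBS reduction; the ketone binds the oxazaborolidine with the larger α-branched alkenyl group (C8) away from the catalyst and hydride is delivered intramolecularly, so the (S)-catalyst should give the (7R)-allylic alcohol by reagent control, with 1,2-reduction only.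

Step 18
Reactants: 27 (1R,5E,9R,11E)-9-[(2S)-1-[(tert-butyldimethylsilyl)oxy]propan-2-yl]-6,12-dimethyl-2-methylidenecyclotetradeca-5,11-dien-1-ol
Product: 28 (1R,5E,9R,11E)-9-[(2S)-1-hydroxypropan-2-yl]-6,12-dimethyl-2-methylidenecyclotetradeca-5,11-dien-1-ol
Conditions: TBAF, THF, 0 °C → rt
Reagents that add atoms: none
Why: Fluoride cleaves the primary silyl ether; nothing else in the molecule is fluoride- or base-sensitive at this stage.

Step 19
Reactants: 28 (1R,5E,9R,11E)-9-[(2S)-1-hydroxypropan-2-yl]-6,12-dimethyl-2-methylidenecyclotetradeca-5,11-dien-1-ol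
Product: 29 (2S)-2-[(1R,3E,7R,11E)-7-hydroxy-4,12-dimethyl-8-methylidenecyclotetradeca-3,11-dien-1-yl]propanoic acid
Conditions: PhI(OAc)2 (2.5 equiv), TEMPO (0.2 equiv), MeCN/H2O 1:1, rt
Reagents that add atoms: water, O
Why: Oxoammonium (TEMPO) oxidation is selective for the unhindered primary alcohol over the secondary allylic C7 hydroxyl; in aqueous acetonitrile the aldehyde hydrate is oxidised on to the acid under conditions that should not epimerise C15.

Step 20
Reactants: 29 (2S)-2-[(1R,3E,7R,11E)-7-hydroxy-4,12-dimethyl-8-methylidenecyclotetradeca-3,11-dien-1-yl]propanoic acid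
Product: 31 (1R,3R,4S,7R,11S,12S,15S)-11,12-epoxy-4,7-dihydroxycembr-8(19)-en-16,3-olide (CNP0262409.1), via bis-epoxy acid 30 (not isolated)
Conditions: L-fructose-derived Shi ketone (0.6 equiv), Oxone, K2CO3, Bu4NHSO4 (cat.), MeCN/DMM/aq borate buffer (pH 10.5), 0 °C; then NaH2PO4 to pH 6–7, rt → 40 °C
Reagents that add atoms: potassium peroxymonosulfate (Oxone), OOS(=O)(=O)[O-].[K+]
Why: Shi epoxidation (chiral dioxirane, spiro transition state) should epoxidise both E-trisubstituted ring olefins with the (S,S) sense, since C3=C4 and C11=C12 have the same local substitution pattern, while the 1,1-disubstituted allylic C8=C19 bond is much less nucleophilic. The C16 carboxylate then opens the 3,4-epoxide by 6-exo attack at C3 with inversion (3S → 3R), leaving the C4 hydroxyl; it cannot reach the 11,12-epoxide, and without acid the neutral C7 hydroxyl should not open either oxirane.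

## Compound list

1 | methyl (R)-3-hydroxy-2-methylpropanoate | COC(=O)[C@H](C)CO | starting material
2 | methyl (R)-3-[(tert-butyldimethylsilyl)oxy]-2-methylpropanoate | COC(=O)[C@H](C)CO[Si](C)(C)C(C)(C)C | intermediate
3 | (R)-3-[(tert-butyldimethylsilyl)oxy]-2-methylpropanal | O=C[C@H](C)CO[Si](C)(C)C(C)(C)C | intermediate
4 | methyl (S,Z)-5-[(tert-butyldimethylsilyl)oxy]-4-methylpent-2-enoate | COC(=O)/C=C\[C@H](C)CO[Si](C)(C)C(C)(C)C | intermediate
5 | methyl (S,Z)-5-hydroxy-4-methylpent-2-enoate | COC(=O)/C=C\[C@H](C)CO | intermediate (not isolated)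
6 | (S)-5-methyl-5,6-dihydro-2H-pyran-2-one | C[C@@H]1COC(=O)C=C1 | intermediate
7 | (4-bromobut-1-yn-1-yl)trimethylsilane | C[Si](C)(C)C#CCCBr | starting material
8 | [4-(trimethylsilyl)but-3-yn-1-yl]magnesium bromide | C[Si](C)(C)C#CCC[Mg]Br | intermediate (not isolated)
9 | (4R,5S)-5-methyl-4-[4-(trimethylsilyl)but-3-yn-1-yl]tetrahydro-2H-pyran-2-one | C[C@@H]1COC(=O)C[C@H]1CCC#C[Si](C)(C)C | intermediate
10 | (4R,5S)-5-methyl-4-[4-(trimethylsilyl)but-3-yn-1-yl]tetrahydro-2H-pyran-2-ol (anomer mixture) | C[C@@H]1COC(O)C[C@H]1CCC#C[Si](C)(C)C | intermediate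
11 | isopropenylmagnesium bromide | CC(=C)[Mg]Br | starting material
12 | (2S,3R,5RS)-2,6-dimethyl-3-[4-(trimethylsilyl)but-3-yn-1-yl]hept-6-ene-1,5-diol | C=C(C)C(O)C[C@H]([C@H](C)CO)CCC#C[Si](C)(C)C | intermediate (not isolated)
13 | (2S,3R,5RS)-3-(but-3-yn-1-yl)-2,6-dimethylhept-6-ene-1,5-diol | C=C(C)C(O)C[C@H]([C@H](C)CO)CCC#C | intermediate
14 | (3RS,5R,6S)-5-(but-3-yn-1-yl)-7-[(tert-butyldimethylsilyl)oxy]-2,6-dimethylhept-1-en-3-ol | C=C(C)C(O)C[C@H]([C@H](C)CO[Si](C)(C)C(C)(C)C)CCC#C | intermediate
15 | E-alkenyl(dimethyl)alane of 14 with the C3 oxygen as its dimethylaluminium alkoxide | C=C(C)C(O[Al](C)C)C[C@H]([C@H](C)CO[Si](C)(C)C(C)(C)C)CC/C(C)=C/[Al](C)C | intermediate (not isolated)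
16 | (3RS,5R,6S)-7-[(tert-butyldimethylsilyl)oxy]-5-[(E)-4-iodo-3-methylbut-3-en-1-yl]-2,6-dimethylhept-1-en-3-ol | C=C(C)C(O)C[C@H]([C@H](C)CO[Si](C)(C)C(C)(C)C)CC/C(C)=C/I | intermediate
17 | (4-ethoxy-4-oxobutyl)zinc bromide | CCOC(=O)CCC[Zn]Br | starting material
18 | ethyl (5E,9R,11RS)-9-[(2S)-1-[(tert-butyldimethylsilyl)oxy]propan-2-yl]-11-hydroxy-6,12-dimethyltrideca-5,12-dienoate | C=C(C)C(O)C[C@H]([C@H](C)CO[Si](C)(C)C(C)(C)C)CC/C(C)=C/CCCC(=O)OCC | intermediate
19 | (5E,9R,11RS)-9-[(2S)-1-[(tert-butyldimethylsilyl)oxy]propan-2-yl]-11-hydroxy-6,12-dimethyltrideca-5,12-dienoic acid | C=C(C)C(O)C[C@H]([C@H](C)CO[Si](C)(C)C(C)(C)C)CC/C(C)=C/CCCC(=O)O | intermediate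
20 | mixed anhydride of 19 and 2,4,6-trichlorobenzoic acid | C=C(C)C(O)C[C@H]([C@H](C)CO[Si](C)(C)C(C)(C)C)CC/C(C)=C/CCCC(=O)OC(=O)c1c(Cl)cc(Cl)cc1Cl | intermediate (not isolated)
21 | (6E,10R,12RS)-10-[(2S)-1-[(tert-butyldimethylsilyl)oxy]propan-2-yl]-7-methyl-12-(prop-1-en-2-yl)oxacyclododec-6-en-2-one | C=C(C)C1C[C@H]([C@H](C)CO[Si](C)(C)C(C)(C)C)CC/C(C)=C/CCCC(=O)O1 | intermediate
22 | 3-[(dimethylamino)methyl] derivative of 21 (mixture at ring C3) | C=C(C)C1C[C@H]([C@H](C)CO[Si](C)(C)C(C)(C)C)CC/C(C)=C/CCC(CN(C)C)C(=O)O1 | intermediate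
23 | trimethylammonium iodide of 22 | C=C(C)C1C[C@H]([C@H](C)CO[Si](C)(C)C(C)(C)C)CC/C(C)=C/CCC(C[N+](C)(C)C)C(=O)O1.[I-] | intermediate (not isolated)
24 | (6E,10R,12RS)-10-[(2S)-1-[(tert-butyldimethylsilyl)oxy]propan-2-yl]-7-methyl-3-methylidene-12-(prop-1-en-2-yl)oxacyclododec-6-en-2-one | C=C(C)C1C[C@H]([C@H](C)CO[Si](C)(C)C(C)(C)C)CC/C(C)=C/CCC(=C)C(=O)O1 | intermediate
25 | (6E,10R,12RS)-10-[(2S)-1-[(tert-butyldimethylsilyl)oxy]propan-2-yl]-7-methyl-2,3-dimethylidene-12-(prop-1-en-2-yl)oxacyclododec-6-ene | C=C(C)C1C[C@H]([C@H](C)CO[Si](C)(C)C(C)(C)C)CC/C(C)=C/CCC(=C)C(=C)O1 | intermediate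
26 | (5E,9R,11E)-9-[(2S)-1-[(tert-butyldimethylsilyl)oxy]propan-2-yl]-6,12-dimethyl-2-methylidenecyclotetradeca-5,11-dien-1-one | C=C1CC/C=C(C)/CC[C@@H]([C@H](C)CO[Si](C)(C)C(C)(C)C)C/C=C(C)/CCC1=O | intermediate
27 | (1R,5E,9R,11E)-9-[(2S)-1-[(tert-butyldimethylsilyl)oxy]propan-2-yl]-6,12-dimethyl-2-methylidenecyclotetradeca-5,11-dien-1-ol | C=C1CC/C=C(C)/CC[C@@H]([C@H](C)CO[Si](C)(C)C(C)(C)C)C/C=C(C)/CC[C@H]1O | intermediate
28 | (1R,5E,9R,11E)-9-[(2S)-1-hydroxypropan-2-yl]-6,12-dimethyl-2-methylidenecyclotetradeca-5,11-dien-1-ol | C=C1CC/C=C(C)/CC[C@@H]([C@H](C)CO)C/C=C(C)/CC[C@H]1O | intermediate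
29 | (2S)-2-[(1R,3E,7R,11E)-7-hydroxy-4,12-dimethyl-8-methylidenecyclotetradeca-3,11-dien-1-yl]propanoic acid | C=C1CC/C=C(C)/CC[C@@H]([C@H](C)C(=O)O)C/C=C(C)/CC[C@H]1O | intermediate
30 | (2S)-2-[(1R,3S,4S,7R,11S,12S)-3,4:11,12-diepoxy-7-hydroxy-4,12-dimethyl-8-methylidenecyclotetradecan-1-yl]propanoic acid | C=C1CC[C@@H]2O[C@@]2(C)CC[C@@H]([C@H](C)C(=O)O)C[C@@H]2O[C@@]2(C)CC[C@H]1O | intermediate (not isolated)
31 | (1R,3R,4S,7R,11S,12S,15S)-11,12-epoxy-4,7-dihydroxycembr-8(19)-en-16,3-olide (CNP0262409.1) | C=C1CC[C@@H]2O[C@@]2(C)CC[C@@H]2C[C@@H](OC(=O)[C@H]2C)[C@@](C)(O)CC[C@H]1O | target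

## Step count and least certain steps

Total step count: 20. Longest linear sequence: 20 steps (1 → 31); 7, 11 and 17 are bought.

Step 16 (key step). The rearrangement may pass in part through a boat or an axial-C2 chair and give Z-C3=C4. The allylic C3–O bond may also ionise instead of shifting, or the dienol ether may hydrolyse, or the α-methylene ketone may oligomerise at 125 °C. Fallback: run the Claisen in open-chain form and close the ring by a carbonyl addition. It sets out from 16. A Johnson–Claisen rearrangement (triethyl orthoacetate, cat. propionic acid, 140 °C) on the isopropenyl carbinol should give ethyl (4E,7R,10E)-7-[(2S)-1-[(tert-butyldimethylsilyl)oxy]propan-2-yl]-11-iodo-4,10-dimethylundeca-4,10-dienoate F1. Negishi coupling with (3-bromobut-3-en-1-yl)zinc iodide gives ethyl (4E,7R,10E)-14-bromo-7-[(2S)-1-[(tert-butyldimethylsilyl)oxy]propan-2-yl]-4,10-dimethylpentadeca-4,10,14-trienoate F2. DIBAL at −78 °C gives the corresponding trienal F3. An intramolecular Nozaki–Hiyama–Kishi reaction (CrCl2, cat. NiCl2, high dilution) gives the cyclotetradecadienol F4 as a C7 epimer mixture, and Dess–Martin oxidation comes back to the route at 26.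

Step 12. The 12-membered ring may close slowly at the hindered allylic hydroxyl, so that dimeric diolide formation and anhydride decomposition compete. Fallback: make the ester bond intermolecularly and close the ring at C10–C11. It sets out from 16. Acylation with 4-iodobutanoyl chloride (pyridine) gives the 4-iodobutanoate ester F5. Zinc insertion into the alkyl C–I bond (Zn, LiCl, THF; the alkenyl iodide is inert at rt) gives the alkylzinc iodide F6. Slow addition to a palladium catalyst (intramolecular Negishi coupling) comes back to the route at 21.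

Step 15. The titanium methylidene may engage the 1,1-disubstituted olefins (titanacycle formation), or the 2-alkoxydiene may hydrolyse or polymerise during work-up. Fallback: postpone the C8=C19 double bond until after the ring expansion. It sets out from 22. Tebbe methylenation of the saturated amino lactone gives the amino enol ether F7. The Claisen rearrangement under the conditions of step 16 gives the β-(dimethylamino)methyl ketone F8. Quaternisation with MeI and elimination with DBU comes back to the route at 26.

Step 20. The ring conformation may oppose the catalyst at one of the two olefins (poor facial selectivity). Once the epoxides are formed, the C7 hydroxyl may attack C4 of the 3,4-epoxide (5-exo, tetrahydrofuran formation) if the medium turns acidic. Fallback: separate the two epoxidations in time so that each meets the catalyst alone. It sets out from 24, in which C11=C12 is the only electron-rich olefin. Shi epoxidation there gives the (11S,12S)-epoxy lactone F9. Steps 15–19 are then repeated on the epoxide series: Tebbe methylenation to the epoxy dienol ether F10, Claisen rearrangement to the epoxy enone F11, CBS reduction to the epoxy allylic alcohol F12, desilylation to the epoxy diol F13, and TEMPO oxidation to the epoxy hydroxy acid F14. A single Shi epoxidation of C3=C4 and lactonisation via 30 comes back to the route at 31.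

## Further compounds

F1 | step 16 | ethyl (4E,7R,10E)-7-[(2S)-1-[(tert-butyldimethylsilyl)oxy]propan-2-yl]-11-iodo-4,10-dimethylundeca-4,10-dienoate | CCOC(=O)CC/C(C)=C/C[C@H]([C@H](C)CO[Si](C)(C)C(C)(C)C)CC/C(C)=C/I
F2 | step 16 | ethyl (4E,7R,10E)-14-bromo-7-[(2S)-1-[(tert-butyldimethylsilyl)oxy]propan-2-yl]-4,10-dimethylpentadeca-4,10,14-trienoate | CCOC(=O)CC/C(C)=C/C[C@H]([C@H](C)CO[Si](C)(C)C(C)(C)C)CC/C(C)=C/CCC(Br)=C
F3 | step 16 | (4E,7R,10E)-14-bromo-7-[(2S)-1-[(tert-butyldimethylsilyl)oxy]propan-2-yl]-4,10-dimethylpentadeca-4,10,14-trienal | O=CCC/C(C)=C/C[C@H]([C@H](C)CO[Si](C)(C)C(C)(C)C)CC/C(C)=C/CCC(Br)=C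
F4 | step 16 | (5E,9R,11E)-9-[(2S)-1-[(tert-butyldimethylsilyl)oxy]propan-2-yl]-6,12-dimethyl-2-methylidenecyclotetradeca-5,11-dien-1-ol (C1 epimer mixture) | C=C1CC/C=C(C)/CC[C@@H]([C@H](C)CO[Si](C)(C)C(C)(C)C)C/C=C(C)/CCC1O
F5 | step 12 | (3RS,5R,6S)-7-[(tert-butyldimethylsilyl)oxy]-5-[(E)-4-iodo-3-methylbut-3-en-1-yl]-2,6-dimethylhept-1-en-3-yl 4-iodobutanoate | C=C(C)C(OC(=O)CCCI)C[C@H]([C@H](C)CO[Si](C)(C)C(C)(C)C)CC/C(C)=C/I
F6 | step 12 | alkylzinc iodide formed from F5 at the 4-position of the butanoate | C=C(C)C(OC(=O)CCC[Zn]I)C[C@H]([C@H](C)CO[Si](C)(C)C(C)(C)C)CC/C(C)=C/I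
F7 | step 15 | (6E,10R,12RS)-10-[(2S)-1-[(tert-butyldimethylsilyl)oxy]propan-2-yl]-3-[(dimethylamino)methyl]-7-methyl-2-methylidene-12-(prop-1-en-2-yl)oxacyclododec-6-ene | C=C(C)C1C[C@H]([C@H](C)CO[Si](C)(C)C(C)(C)C)CC/C(C)=C/CCC(CN(C)C)C(=C)O1
F8 | step 15 | (5E,9R,11E)-9-[(2S)-1-[(tert-butyldimethylsilyl)oxy]propan-2-yl]-2-[(dimethylamino)methyl]-6,12-dimethylcyclotetradeca-5,11-dien-1-one | CN(C)CC1CC/C=C(C)/CC[C@@H]([C@H](C)CO[Si](C)(C)C(C)(C)C)C/C=C(C)/CCC1=O
F9 | step 20 | (11S,12S)-11,12-epoxide (cembrane numbering) of 24 | C=C(C)C1C[C@H]([C@H](C)CO[Si](C)(C)C(C)(C)C)CC[C@]2(C)O[C@H]2CCC(=C)C(=O)O1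
F10 | step 20 | (11S,12S)-11,12-epoxide (cembrane numbering) of 25 | C=C(C)C1C[C@H]([C@H](C)CO[Si](C)(C)C(C)(C)C)CC[C@]2(C)O[C@H]2CCC(=C)C(=C)O1
F11 | step 20 | (11S,12S)-11,12-epoxide (cembrane numbering) of 26 | C=C1CC[C@@H]2O[C@@]2(C)CC[C@@H]([C@H](C)CO[Si](C)(C)C(C)(C)C)C/C=C(C)/CCC1=O
F12 | step 20 | (11S,12S)-11,12-epoxide (cembrane numbering) of 27 | C=C1CC[C@@H]2O[C@@]2(C)CC[C@@H]([C@H](C)CO[Si](C)(C)C(C)(C)C)C/C=C(C)/CC[C@H]1O
F13 | step 20 | (11S,12S)-11,12-epoxide (cembrane numbering) of 28 | C=C1CC[C@@H]2O[C@@]2(C)CC[C@@H]([C@H](C)CO)C/C=C(C)/CC[C@H]1O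
F14 | step 20 | (11S,12S)-11,12-epoxide (cembrane numbering) of 29 | C=C1CC[C@@H]2O[C@@]2(C)CC[C@@H]([C@H](C)C(=O)O)C/C=C(C)/CC[C@H]1O
A1 | alternative 1 | seco iodoalkene aldehyde: 31 opened between C7 (aldehyde) and C8 (2-iodoalkene) | C=C(I)CC[C@@H]1O[C@@]1(C)CC[C@@H]1C[C@@H](OC(=O)[C@H]1C)[C@@](C)(O)CCC=O
A2 | alternative 2 | 14-membered β-keto macrolactone (C7 ketone, malonyl carbon between C6 and the C3 oxygen, isopropenyl on C3) | C=C(C)C1C[C@H]([C@H](C)CO[Si](C)(C)C(C)(C)C)CC/C(C)=C/CCCC(=O)CC(=O)O1
A3 | alternative 2 | (4E,8R,10E)-8-[(2S)-1-[(tert-butyldimethylsilyl)oxy]propan-2-yl]-5,11-dimethylcyclotetradeca-4,10-dien-1-one (26 without C19) | O=C1CCC/C=C(C)/CC[C@@H]([C@H](C)CO[Si](C)(C)C(C)(C)C)C/C=C(C)/CC1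
A4 | alternative 3 | (1R,3R,4S,7E,11S,12S,15S)-11,12-epoxy-4-hydroxycembr-7-en-16,3-olide | C/C1=C\CC[C@](C)(O)[C@H]2C[C@H]([C@H](C)C(=O)O2)CC[C@]3(C)O[C@H]3CC1
A5 | alternative 3 | 7-hydroperoxide corresponding to 31 | C=C1CC[C@@H]2O[C@@]2(C)CC[C@@H]2C[C@@H](OC(=O)[C@H]2C)[C@@](C)(O)CC[C@H]1OO
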